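**Plan**

Labdane numbering is used (ring A: C1–C5 and C10; ring B: C5–C10; side chain C11–C16; C17 is the exocyclic CH2).
Retrosynthesis cuts C8=C17 (Wittig), C9–C11 (alkylation by a C11–C16 iodide made from (R)-linalool), C1–C2 (radical closure of ring A), the C1–C10 link (CH2 delivered through a temporary cyclopropane on C9–C10) and C4–C5 (Ireland–Claisen).
Forward: ring B is bought as 2-methylcyclohex-2-enone; the C4(Me2)–C3–C2 arm is put on C5, C8 is oxidized, the cyclopropane is fused on and opened to CH2I on C10, ring A is closed, then the side chain and the methylene are added.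
Enabling feature: C3 carries bromine between quaternary C4 and the CH2 C2, and C1 is a CH2 on quaternary C10. Ring A can therefore close by 6-endo attack of a C1 radical on the CH2 end of a C4–C3(Br)=C2H2 bromoalkene, which forms the ring and the C–Br stereocentre in one event.
Stereochemistry: C5 from a CBS reduction relayed by the suprafacial [3,3] shift; C10 by cyclopropanation anti to the C5 arm; C3 by axial hydrogen-atom transfer (bromine equatorial); C9 by alkylation anti to the C10 methyl; C13 from (R)-linalool.

Key step: step 9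

Assumption: commercial (R)-(−)-linalool of high enantiomeric purity is used, and the CBS reduction is taken to follow its usual facial model (alkenyl arm as the large group).

**Route**

Step 1
Reactants: 1 2-methylcyclohex-2-en-1-one
Product: 2 (1R)-2-methylcyclohex-2-en-1-ol
Conditions: (S)-2-methyl-CBS-oxazaborolidine (10 mol%), BH3·SMe2, THF, −20 °C; then MeOH
Reagents that add atoms: none
Why: CBS reduction, in which the alkenyl arm acts as the large group so that hydride reaches one carbonyl face and the catalyst sets the R carbinol centre.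

Step 2
Reactants: 2 (1R)-2-methylcyclohex-2-en-1-ol
Product: 3 (1R)-2-methylcyclohex-2-en-1-yl 2-methylpropanoate
Conditions: i-PrCOCl, Et3N, DMAP (cat.), CH2Cl2, 0 °C → rt
Reagents that add atoms: isobutyryl chloride CC(C)C(=O)Cl
Why: Acylation of a secondary allylic alcohol by an acid chloride under nucleophilic catalysis, which leaves the carbinol centre untouched.

Step 3
Reactants: 3 (1R)-2-methylcyclohex-2-en-1-yl 2-methylpropanoate
Product: 6 2-methyl-2-[(1S)-2-methylcyclohex-2-en-1-yl]propanoic acid, via silyl ketene acetal 4 (not isolated), via trimethylsilyl ester 5 (not isolated)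
Conditions: LiN(i-Pr)2, THF, −78 °C; Me3SiCl; −78 → 65 °C; then aq. HCl
Reagents that add atoms: none
Why: Ireland–Claisen rearrangement, in which the symmetric isobutyrate ketene acetal needs no enolate-geometry control and the suprafacial [3,3] shift forms the C4–C5 bond on the ring face that carried oxygen, so the carbinol chirality becomes the C5 stereocentre while the alkene moves to C9=C10.

Step 4
Reactants: 6 2-methyl-2-[(1S)-2-methylcyclohex-2-en-1-yl]propanoic acid
Product: 7 3-methyl-3-[(1S)-2-methylcyclohex-2-en-1-yl]butan-2-one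
Conditions: MeLi (2.5 equiv), Et2O, 0 °C → rt; then poured into cold aq. HCl
Reagents that add atoms: methyllithium [Li]C
Why: Ketone synthesis from a carboxylic acid and two equivalents of an alkyllithium, where the hindered gem-diolate resists further addition and gives the methyl ketone only on acidic quench.

Step 5
Reactants: 7 3-methyl-3-[(1S)-2-methylcyclohex-2-en-1-yl]butan-2-one
Product: 8 (6S)-6-(3-bromo-2-methylbut-3-en-2-yl)-1-methylcyclohex-1-ene
Conditions: (PhO)3P, Br2, CH2Cl2, −60 °C; then 7, Et3N, −60 → 40 °C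
Reagents that add atoms: bromine BrBr
Why: Ketone-to-vinyl-bromide conversion with the triphenyl phosphite–bromine reagent (O-phosphonium activation, bromide addition, base-induced elimination), regiochemically unambiguous because only the methyl side carries α-hydrogens.

Step 6
Reactants: 8 (6S)-6-(3-bromo-2-methylbut-3-en-2-yl)-1-methylcyclohex-1-ene
Product: 9 (4S)-4-(3-bromo-2-methylbut-3-en-2-yl)-3-methylcyclohex-2-en-1-one
Conditions: CrO3, 3,5-dimethylpyrazole, CH2Cl2, −20 °C
Reagents that add atoms: chromium trioxide O=[Cr](=O)=O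
Why: Allylic oxidation of the ring CH2 next to the vinylic CH of a trisubstituted cyclohexene to the β-methyl enone, the other allylic sites being a methyl group and a shielded methine, with no stereocentre touched.

Step 7
Reactants: 9 (4S)-4-(3-bromo-2-methylbut-3-en-2-yl)-3-methylcyclohex-2-en-1-one
Product: 10 (1R,5S,6R)-5-(3-bromo-2-methylbut-3-en-2-yl)-6-methylbicyclo[4.1.0]heptan-2-one
Conditions: Me3S(O)I, NaH, DMSO, rt → 50 °C
Reagents that add atoms: trimethylsulfoxonium iodide C[S+](C)(C)=O.[I-]
Why: Corey–Chaykovsky cyclopropanation, in which the sulfoxonium ylide adds to the β-carbon on the face opposite the bulky C5 arm and closes by 3-exo-tet displacement, so the quaternary C10 is set with its new CH2 (C1) trans to that arm.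

Step 8
Reactants: 10 (1R,5S,6R)-5-(3-bromo-2-methylbut-3-en-2-yl)-6-methylbicyclo[4.1.0]heptan-2-one
Product: 12 (3S,4R)-4-(3-bromo-2-methylbut-3-en-2-yl)-3-(iodomethyl)-3-methylcyclohexan-1-one, via trimethylsilyl enol ether 11 (not isolated)
Conditions: Me3SiI, 2,6-di-tert-butyl-4-methylpyridine (cat.), CH2Cl2, −40 → 0 °C; then 0.5 M HCl, THF, 0 °C
Reagents that add atoms: iodotrimethylsilane C[Si](C)(C)I
Why: Homoconjugate opening of a cyclopropyl ketone by a silyl iodide, where iodide attacks the unhindered cyclopropane CH2 and cleaves the bond that overlaps with the activated carbonyl, and hydrolysis of the enol ether returns the ketone with both stereocentres intact.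

Step 9
Reactants: 12 (3S,4R)-4-(3-bromo-2-methylbut-3-en-2-yl)-3-(iodomethyl)-3-methylcyclohexan-1-one
Product: 13 (4aS,6R,8aS)-6-bromo-5,5,8a-trimethyloctahydronaphthalen-2(1H)-one
Conditions: (Me3Si)3SiH (1.2 equiv, syringe pump), AIBN (cat.), PhH (0.005 M), 80 °C
Reagents that add atoms: none
Why: Proposed new method: the silyl radical abstracts iodine from the neopentyl C–I bond, the primary C1 radical adds to the unsubstituted terminus (C2) of the 2-bromoalkene, and the α-bromo radical at C3 takes a hydrogen atom from the silane, which carries the chain. The closest known reaction type is the silane- or stannane-mediated 6-endo-trig cyclization of hex-5-enyl radicals substituted at the internal alkene carbon, together with the known addition of alkyl radicals to the CH2 end of vinyl halides. Ring A closes in the 6-endo-trig mode through a chair transition state in which the CH2 radical on C10 and the tertiary arm on C5 are both equatorial on ring B, so the trans ring fusion fixed in steps 3 and 7 is kept. The new C3 stereocentre is set by axial hydrogen delivery from the face opposite the axial methyl groups on C4 and C10, which leaves bromine equatorial. The step needs 6-endo over 5-exo closure (the 5-exo radical would expel a bromine atom) and abstraction of iodine in preference to bromine. The first is secured by bromine on the internal alkene carbon, by the neopentyl position of that carbon next to quaternary C4 and by the stabilization of the α-bromo radical; the second by the much faster abstraction of iodine from an alkyl iodide, helped by slow addition of a small excess of silane.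

Step 10
Reactants: 13 (4aS,6R,8aS)-6-bromo-5,5,8a-trimethyloctahydronaphthalen-2(1H)-one
Product: 14 (4aS,6R,8aS)-6-bromo-5,5,8a-trimethyl-4a,5,6,7,8,8a-hexahydronaphthalen-2(1H)-one
Conditions: IBX (2-iodoxybenzoic acid), DMSO–PhF, 70 °C
Reagents that add atoms: none
Why: IBX dehydrogenation of a ketone through its enol, regiospecific here because the other α-carbon (C9) is attached to quaternary C10 and cannot become part of an enone.

Step 11
Reactants: 15 (3R)-3,7-dimethylocta-1,6-dien-3-ol ((R)-linalool)
Product: 16 {[(3R)-3,7-dimethylocta-1,6-dien-3-yl]oxy}triethylsilane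
Conditions: Et3SiOTf, 2,6-lutidine, CH2Cl2, −78 → 0 °C
Reagents that add atoms: triethylsilyl trifluoromethanesulfonate CC[Si](CC)(CC)OS(=O)(=O)C(F)(F)F
Why: Silylation of a tertiary alcohol with a silyl triflate and a hindered pyridine base, in which the stereocentre takes no part.

Step 12
Reactants: 16 {[(3R)-3,7-dimethylocta-1,6-dien-3-yl]oxy}triethylsilane
Product: 18 (4R)-4-methyl-4-(triethylsilyloxy)hex-5-enal, via ozonide 17 (not isolated)
Conditions: O3 (1 equiv), CH2Cl2, −78 °C; then PPh3, −78 °C → rt
Reagents that add atoms: ozone [O-][O+]=O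
Why: Chemoselective ozonolysis, in which the electron-rich trisubstituted alkene reacts far faster than the monosubstituted vinyl group beside the silyloxy carbon and reductive work-up gives the aldehyde.

Step 13
Reactants: 18 (4R)-4-methyl-4-(triethylsilyloxy)hex-5-enal
Product: 19 (4R)-4-methyl-4-(triethylsilyloxy)hex-5-enoic acid
Conditions: NaClO2, NaH2PO4, 2-methyl-2-butene, t-BuOH–H2O, 0 °C → rt
Reagents that add atoms: sodium chlorite [Na+].[O-]Cl=O
Why: Pinnick oxidation of an aldehyde to the acid under buffered conditions with an alkene scavenger, which leaves the silyl ether and the vinyl group alone.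

Step 14
Reactants: 19 (4R)-4-methyl-4-(triethylsilyloxy)hex-5-enoic acid
Product: 21 triethyl{[(3R)-5-iodo-3-methylpent-1-en-3-yl]oxy}silane, via Barton ester 20 (not isolated)
Conditions: N-hydroxypyridine-2-thione, DCC, DMAP (cat.), CH2Cl2, 0 °C, dark; then CHI3, hν (tungsten lamp), rt
Reagents that add atoms: iodoform IC(I)I
Why: Barton decarboxylative iodination, in which the thiohydroxamate ester fragments under light to a primary radical that abstracts iodine from iodoform in a chain; this pent-4-enyl-type radical does not cyclize and the remote stereocentre is untouched.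

Step 15
Reactants: 14 (4aS,6R,8aS)-6-bromo-5,5,8a-trimethyl-4a,5,6,7,8,8a-hexahydronaphthalen-2(1H)-one; 21 triethyl{[(3R)-5-iodo-3-methylpent-1-en-3-yl]oxy}silane
Product: 22 (1R,4aS,6R,8aR)-6-bromo-5,5,8a-trimethyl-1-[(3R)-3-methyl-3-(triethylsilyloxy)pent-4-en-1-yl]-4a,5,6,7,8,8a-hexahydronaphthalen-2(1H)-one
Conditions: LiN(i-Pr)2, THF, −78 °C; then 21, DMPU, −78 → −20 °C
Reagents that add atoms: none
Why: Kinetic α'-deprotonation of the cyclohexenone gives the cross-conjugated lithium enolate at C9, which is alkylated (SN2) by the primary iodide on the face opposite the axial C10 methyl, setting C9 with the side chain trans to that methyl.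

Step 16
Reactants: 22 (1R,4aS,6R,8aR)-6-bromo-5,5,8a-trimethyl-1-[(3R)-3-methyl-3-(triethylsilyloxy)pent-4-en-1-yl]-4a,5,6,7,8,8a-hexahydronaphthalen-2(1H)-one
Product: 23 (1R,4aS,6R,8aR)-6-bromo-5,5,8a-trimethyl-1-[(3R)-3-methyl-3-(triethylsilyloxy)pent-4-en-1-yl]octahydronaphthalen-2(1H)-one
Conditions: LiBH(s-Bu)3, THF, −78 °C; then H2O
Reagents that add atoms: none
Why: Conjugate reduction of a β-unsubstituted cyclohexenone by a bulky trialkylborohydride, where the hindered carbonyl disfavours 1,2-attack and the enolate forms on the C7 side, so the C9 centre is not epimerized.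

Step 17
Reactants: 23 (1R,4aS,6R,8aR)-6-bromo-5,5,8a-trimethyl-1-[(3R)-3-methyl-3-(triethylsilyloxy)pent-4-en-1-yl]octahydronaphthalen-2(1H)-one
Product: 25 (3R)-5-[(1S,4aS,6R,8aS)-6-bromo-5,5,8a-trimethyl-2-methylidenedecahydronaphthalen-1-yl]-3-methylpent-1-en-3-ol, via triethylsilyl ether 24 (not isolated)
Conditions: Ph3PCH3Br, KOt-Bu, THF, 0 → 65 °C; then n-Bu4NF, THF, rt
Reagents that add atoms: methyltriphenylphosphonium bromide C[P+](c1ccccc1)(c1ccccc1)c1ccccc1.[Br-]
Why: Wittig methylenation of the hindered ketone followed by fluoride cleavage of the silyl ether, where the C9 hydrogen is equatorial and poorly aligned for enolization and so should survive the basic ylide.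

**Compound list**

1 | 2-methylcyclohex-2-en-1-one | CC1=CCCCC1=O | starting material
2 | (1R)-2-methylcyclohex-2-en-1-ol | O[C@@H]1CCCC=C1C | intermediate
3 | (1R)-2-methylcyclohex-2-en-1-yl 2-methylpropanoate | CC(C)C(=O)O[C@@H]1CCCC=C1C | intermediate
4 | trimethylsilyl ketene acetal of 3 | CC(C)=C(O[Si](C)(C)C)O[C@@H]1CCCC=C1C | intermediate
5 | trimethylsilyl 2-methyl-2-[(1S)-2-methylcyclohex-2-en-1-yl]propanoate | CC1=CCCC[C@@H]1C(C)(C)C(=O)O[Si](C)(C)C | intermediate
6 | 2-methyl-2-[(1S)-2-methylcyclohex-2-en-1-yl]propanoic acid | CC1=CCCC[C@@H]1C(C)(C)C(=O)O | intermediate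
7 | 3-methyl-3-[(1S)-2-methylcyclohex-2-en-1-yl]butan-2-one | CC1=CCCC[C@@H]1C(C)(C)C(C)=O | intermediate
8 | (6S)-6-(3-bromo-2-methylbut-3-en-2-yl)-1-methylcyclohex-1-ene | CC1=CCCC[C@@H]1C(C)(C)C(Br)=C | intermediate
9 | (4S)-4-(3-bromo-2-methylbut-3-en-2-yl)-3-methylcyclohex-2-en-1-one | O=C1CC[C@H](C(C)(C)C(Br)=C)C(C)=C1 | intermediate
10 | (1R,5S,6R)-5-(3-bromo-2-methylbut-3-en-2-yl)-6-methylbicyclo[4.1.0]heptan-2-one | O=C1CC[C@H](C(C)(C)C(Br)=C)[C@@]2(C)C[C@@H]12 | intermediate
11 | {[(3R,4R)-4-(3-bromo-2-methylbut-3-en-2-yl)-3-(iodomethyl)-3-methylcyclohex-1-en-1-yl]oxy}trimethylsilane | C[Si](C)(C)OC1=C[C@](C)(CI)[C@@H](C(C)(C)C(Br)=C)CC1 | intermediate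
12 | (3S,4R)-4-(3-bromo-2-methylbut-3-en-2-yl)-3-(iodomethyl)-3-methylcyclohexan-1-one | O=C1CC[C@H](C(C)(C)C(Br)=C)[C@@](C)(CI)C1 | intermediate
13 | (4aS,6R,8aS)-6-bromo-5,5,8a-trimethyloctahydronaphthalen-2(1H)-one (trans-fused, bromine equatorial) | O=C1CC[C@@H]2C(C)(C)[C@H](Br)CC[C@@]2(C)C1 | intermediate
14 | (4aS,6R,8aS)-6-bromo-5,5,8a-trimethyl-4a,5,6,7,8,8a-hexahydronaphthalen-2(1H)-one | O=C1C=C[C@@H]2C(C)(C)[C@H](Br)CC[C@@]2(C)C1 | intermediate
15 | (3R)-3,7-dimethylocta-1,6-dien-3-ol ((R)-linalool) | C=C[C@](C)(O)CCC=C(C)C | starting material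
16 | {[(3R)-3,7-dimethylocta-1,6-dien-3-yl]oxy}triethylsilane | C=C[C@](C)(O[Si](CC)(CC)CC)CCC=C(C)C | intermediate
17 | 3,3-dimethyl-5-[(3R)-3-methyl-3-(triethylsilyloxy)pent-4-en-1-yl]-1,2,4-trioxolane (both epimers at the ring CH) | C=C[C@](C)(O[Si](CC)(CC)CC)CCC1OOC(C)(C)O1 | intermediate
18 | (4R)-4-methyl-4-(triethylsilyloxy)hex-5-enal | C=C[C@](C)(O[Si](CC)(CC)CC)CCC=O | intermediate
19 | (4R)-4-methyl-4-(triethylsilyloxy)hex-5-enoic acid | C=C[C@](C)(O[Si](CC)(CC)CC)CCC(=O)O | intermediate
20 | 2-thioxopyridin-1(2H)-yl (4R)-4-methyl-4-(triethylsilyloxy)hex-5-enoate | C=C[C@](C)(O[Si](CC)(CC)CC)CCC(=O)On1ccccc1=S | intermediate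
21 | triethyl{[(3R)-5-iodo-3-methylpent-1-en-3-yl]oxy}silane | C=C[C@](C)(O[Si](CC)(CC)CC)CCI | intermediate
22 | (1R,4aS,6R,8aR)-6-bromo-5,5,8a-trimethyl-1-[(3R)-3-methyl-3-(triethylsilyloxy)pent-4-en-1-yl]-4a,5,6,7,8,8a-hexahydronaphthalen-2(1H)-one | O=C1C=C[C@@H]2C(C)(C)[C@H](Br)CC[C@@]2(C)[C@H]1CC[C@@](C)(O[Si](CC)(CC)CC)C=C | intermediate
23 | (1R,4aS,6R,8aR)-6-bromo-5,5,8a-trimethyl-1-[(3R)-3-methyl-3-(triethylsilyloxy)pent-4-en-1-yl]octahydronaphthalen-2(1H)-one | O=C1CC[C@@H]2C(C)(C)[C@H](Br)CC[C@@]2(C)[C@H]1CC[C@@](C)(O[Si](CC)(CC)CC)C=C | intermediate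
24 | {[(3R)-5-[(1S,4aS,6R,8aS)-6-bromo-5,5,8a-trimethyl-2-methylidenedecahydronaphthalen-1-yl]-3-methylpent-1-en-3-yl]oxy}triethylsilane | C=C1CC[C@@H]2C(C)(C)[C@H](Br)CC[C@@]2(C)[C@H]1CC[C@@](C)(O[Si](CC)(CC)CC)C=C | intermediate
25 | (3R)-5-[(1S,4aS,6R,8aS)-6-bromo-5,5,8a-trimethyl-2-methylidenedecahydronaphthalen-1-yl]-3-methylpent-1-en-3-ol | C=C[C@](C)(O)CC[C@H]1C(=C)CC[C@@H]2C(C)(C)[C@H](Br)CC[C@]21C | target

**Count and risks**

Total step count: 17. Longest linear sequence: 13 steps (steps 1–10 and 15–17); steps 11–14 make the side-chain iodide.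

Steps most likely to fail:

1. Step 9 (proposed new method). The radical may close in the 5-exo mode at the bromine-bearing carbon and then lose a bromine atom, or be reduced before it closes. The fallback uses known chemistry: ring A is closed at the same bond by an aldol condensation and the bromine is brought in afterwards. It sets out from 7 and comes back at 13.
   - Allylic oxidation as in step 6 should give the enedione F1.
   - Conjugate addition of vinylmagnesium bromide (CuBr·SMe2, Me3SiCl, THF, −78 °C), anti to the C5 arm, should give the vinyl diketone F2.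
   - Ozonolysis (O3; PPh3) should give the keto aldehyde F3.
   - Aldol condensation of the methyl ketone onto the aldehyde (KOH, MeOH) should give the bicyclic enedione F4.
   - Hydrogenation (H2, palladium on carbon) should give the dione F5.
   - Ketalization of the unhindered ring-B ketone (ethylene glycol, pyridinium p-toluenesulfonate) should give the keto ketal F6.
   - The triphenyl phosphite–bromine reagent as in step 5 should give the ring vinyl bromide F7.
   - Hydrogen-atom-transfer hydrogenation (Mn(dpm)3, PhSiH3, t-BuOOH, i-PrOH), which reduces haloalkenes without loss of halogen and under thermodynamic stereocontrol, should give the equatorial bromo ketal F8.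
   - Aqueous HCl in acetone then frees 13.

2. Step 15. SN2 attack at the hindered enolate carbon may be slow, so that elimination of HI from the iodide or proton transfer between enolate and product takes over. The fallback builds the side chain stepwise from a more reactive acceptor and sets C13 by reagent control. It sets out from 14 and comes back at 25.
   - Michael addition of the same lithium enolate to methyl vinyl ketone should give the diketone F9.
   - Horner–Wadsworth–Emmons olefination of the unhindered methyl ketone (triethyl phosphonoacetate, NaH) should give the (E)-enoate F10.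
   - Conjugate reduction as in step 16 should give the keto ester F11.
   - Wittig methylenation as in step 17 (no fluoride) should give the diene ester F12.
   - Reduction with i-Bu2AlH should give the allylic alcohol F13.
   - Sharpless asymmetric epoxidation (Ti(Oi-Pr)4, D-(−)-diethyl tartrate, t-BuOOH) should give the epoxy alcohol F14.
   - PPh3, I2 and imidazole should give the epoxy iodide F15.
   - Zinc dust in acetic acid–ethanol opens it reductively to the tertiary allylic alcohol 25.

3. Step 5. Ionization at the neopentyl carbonyl carbon may lead to skeletal rearrangement, or electrophilic bromine may attack the ring alkene. The fallback separates enolization from halide introduction. It sets out from 7 and comes back at 8.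
   - Kinetic enolization and triflation (KN(SiMe3)2, PhNTf2, THF, −78 °C) should give the enol triflate F16.
   - Ruthenium-catalysed triflate–bromide exchange ([Cp*Ru(MeCN)3]OTf, LiBr) should then give 8.

**Further compounds**

F1 | step 9 | (4S)-3-methyl-4-(3-methyl-2-oxobutan-2-yl)cyclohex-2-en-1-one | O=C1CC[C@H](C(C)(C)C(C)=O)C(C)=C1
F2 | step 9 | (3R,4S)-3-ethenyl-3-methyl-4-(3-methyl-2-oxobutan-2-yl)cyclohexan-1-one | O=C1CC[C@H](C(C)(C)C(C)=O)[C@@](C)(C=C)C1
F3 | step 9 | 1-methyl-2-(3-methyl-2-oxobutan-2-yl)-5-oxocyclohexane-1-carbaldehyde (formyl trans to the side chain) | O=C1CC[C@H](C(C)(C)C(C)=O)[C@@](C)(C=O)C1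
F4 | step 9 | 5,5,8a-trimethyl-3,4,4a,5-tetrahydronaphthalene-2,6(1H,8aH)-dione (trans-fused) | O=C1CC[C@@H]2C(C)(C)C(=O)C=C[C@@]2(C)C1
F5 | step 9 | 5,5,8a-trimethyloctahydronaphthalene-2,6-dione (trans-fused) | O=C1CC[C@@H]2C(C)(C)C(=O)CC[C@@]2(C)C1
F6 | step 9 | 2-(ethylene ketal) of F5 (ketone beside the gem-dimethyl carbon free) | O1CCOC12CC[C@@H]3C(C)(C)C(=O)CC[C@@]3(C)C2
F7 | step 9 | ethylene ketal of 6-bromo-5,5,8a-trimethyl-3,4,4a,5,8,8a-hexahydronaphthalen-2(1H)-one | O1CCOC12CC[C@@H]3C(C)(C)C(Br)=CC[C@@]3(C)C2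
F8 | step 9 | ethylene ketal of 13 | O1CCOC12CC[C@@H]3C(C)(C)[C@H](Br)CC[C@@]3(C)C2
F9 | step 15 | 1-(3-oxobutyl) derivative of 14 (side chain trans to the angular methyl) | O=C1C=C[C@@H]2C(C)(C)[C@H](Br)CC[C@@]2(C)[C@H]1CCC(C)=O
F10 | step 15 | ethyl (2E)-3-methylpent-2-enoate carrying the enone core of 14 at C5 | O=C1C=C[C@@H]2C(C)(C)[C@H](Br)CC[C@@]2(C)[C@H]1CC/C(C)=C/C(=O)OCC
F11 | step 15 | ring-saturated keto ester from F10 | O=C1CC[C@@H]2C(C)(C)[C@H](Br)CC[C@@]2(C)[C@H]1CC/C(C)=C/C(=O)OCC
F12 | step 15 | 2-methylidene ester from F11 | C=C1CC[C@@H]2C(C)(C)[C@H](Br)CC[C@@]2(C)[C@H]1CC/C(C)=C/C(=O)OCC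
F13 | step 15 | (2E)-allylic alcohol from F12 | C=C1CC[C@@H]2C(C)(C)[C@H](Br)CC[C@@]2(C)[C@H]1CC/C(C)=C/CO
F14 | step 15 | (2R,3R)-2,3-epoxy alcohol from F13 | C=C1CC[C@@H]2C(C)(C)[C@H](Br)CC[C@@]2(C)[C@H]1CC[C@@]3(C)O[C@@H]3CO
F15 | step 15 | epoxy iodide from F14 | C=C1CC[C@@H]2C(C)(C)[C@H](Br)CC[C@@]2(C)[C@H]1CC[C@@]3(C)O[C@@H]3CI
F16 | step 5 | 3-methyl-3-[(1S)-2-methylcyclohex-2-en-1-yl]but-1-en-2-yl trifluoromethanesulfonate | CC1=CCCC[C@@H]1C(C)(C)C(=C)OS(=O)(=O)C(F)(F)F
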